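**Retrosynthetic overview**
1. Side chain: the C12–C13 bond comes from alkylation of the (S)-lactic acid-derived dioxolanone enolate with C12 iodide 22 (sets C13); C14=C15 comes from lactol methylenation.
2. Ring A decoration on the lactone: the equatorial C3 bromide comes from HAT hydrogenation of the C2=C3 alkenyl bromide; the second C4 methyl comes from α′-methylation of the Δ1-3-ketone.
3. Ring B (formed second): SmI2 ketyl–olefin closure C8–C9 of keto enoate 9, which also gives the 12,8-lactone and sets C8 and C9.
4. Ring A (formed first): catalytic enantioselective Diels–Alder reaction of silyloxydiene 2 with (E)-enal 7, forming C1–C10 and C4–C5.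
5. Feature used: ring A carries a carbonyl-level carbon C3 next to C4 (a silyl enol ether after cycloaddition), and its trans C5–H/C10–CH3 pair is the (E)-2-methyl enal unit C10(CH3)=C5 of 7.

Key step: step 4

Numbering: labdane numbering throughout (ring A = C1–C5 and C10; ring B = C5–C10; C17 on C8, C20 on C10, side chain C11–C16).
Assumption: the (S)-diphenylprolinol-derived catalyst is taken to expose the enal face that leads to 8, by analogy with its known sense for α-methyl enals; the (R)-catalyst would be used if the sense proved opposite.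

**Route**

Step 1
Reactants: 1 ethyl vinyl ketone
Product: 2 (Z)-3-(triisopropylsilyloxy)penta-1,3-diene
Conditions: i-Pr3SiOTf, Et3N, CH2Cl2, 0 °C
Reagents that add atoms: triisopropylsilyl triflate, CC(C)[Si](C(C)C)(C(C)C)OS(=O)(=O)C(F)(F)F
Why: Soft enolisation of the ethyl ketone with silyl triflate and amine (silyl enol ether formation) gives the 2-silyloxydiene, the (Z)-enol ether being favoured because the methyl group stays away from the vinyl group.

Step 2
Reactants: 3 hex-5-en-2-one
Product: 5 4-oxopentanal, via ozonide 4 (not isolated)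
Conditions: O3, CH2Cl2, −78 °C; then PPh3, −78 → 23 °C
Reagents that add atoms: ozone, [O-][O+]=O
Why: Ozonolysis with reductive work-up cleaves the terminal alkene to the aldehyde and leaves the methyl ketone untouched.

Step 3
Reactants: 5 4-oxopentanal; 6 2-(triphenylphosphoranylidene)propanal
Product: 7 (E)-2-methyl-6-oxohept-2-enal
Conditions: CH2Cl2, 23 → 40 °C
Reagents that add atoms: none
Why: Wittig olefination with the formyl-stabilised ylide takes place only at the aldehyde, not at the ketone, and gives the (E)-trisubstituted enal as expected for a stabilised ylide.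

Step 4
Reactants: 2 (Z)-3-(triisopropylsilyloxy)penta-1,3-diene; 7 (E)-2-methyl-6-oxohept-2-enal
Product: 8 (1R,5S,6R)-1,5-dimethyl-6-(3-oxobutyl)-4-(triisopropylsilyloxy)cyclohex-3-ene-1-carbaldehyde (ring carbons 1, 5, 6 = labdane C10, C4, C5)
Conditions: (S)-3,3-diphenyl-1-(o-tolyl)tetrahydro-1H,3H-pyrrolo[1,2-c][1,3,2]oxazaborole (20 mol%) activated with HNTf2, CH2Cl2, −78 → −20 °C; Et3N quench
Reagents that add atoms: none
Why: The protonated oxazaborolidine binds the formyl oxygen of the s-trans enal 7 and lowers its LUMO, and the enol-ether terminus C4 of 2, its most nucleophilic carbon, bonds to the β-carbon C5 slightly ahead of C1–C10 in a concerted asynchronous [4+2] cycloaddition, the established catalytic enantioselective Diels–Alder reaction of α-methyl enals with 2-silyloxydienes. Ring A is closed in this one intermolecular step as a six-membered ring by two bonds (C4–C5 and C1–C10) formed suprafacially on both partners. C10 and C5 arise together from the (E)-geometry of 7, which places the formyl carbon C9 and the C6 chain trans and so fixes the trans C5–H/C20 relationship, while the absolute sense at both centres is set by the catalyst, which shields one face of the bound enal. C4 depends on exo or endo approach (drawn for formyl exo) and is of no consequence, because it is planarised in step 8. The step needs regioselectivity para to the silyloxy group and chemoselectivity for the enal over the side-chain ketone; the first is secured by the 3-silyloxy donor, which outweighs the terminal methyl group, the second by the stronger binding and far higher reactivity of the conjugated aldehyde.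

Step 5
Reactants: 8 ring A cycloadduct
Product: 9 ethyl (E)-3-[1,5-dimethyl-6-(3-oxobutyl)-4-(triisopropylsilyloxy)cyclohex-3-en-1-yl]prop-2-enoate, ring configuration as in 8
Conditions: Ph3P=CHCO2Et, toluene, 90 °C
Reagents that add atoms: ethyl (triphenylphosphoranylidene)acetate, CCOC(=O)C=P(c1ccccc1)(c1ccccc1)c1ccccc1
Why: Wittig olefination with an ester-stabilised ylide engages the non-enolisable quaternary aldehyde but not the methyl ketone, is neutral enough for the silyl enol ether, and gives the (E)-enoate (C9=C11, C12 ester).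

Step 6
Reactants: 9 keto enoate
Product: 11 tricyclic lactone silyl enol ether (3-triisopropylsilyloxy-Δ2, one methyl on C4, 13,14,15,16-tetranorlabdan-12,8-olide skeleton; trans-decalin, C8–O and C9–C11 trans, C5, C8, C9, C10 as in the target), via hydroxy ester 10 (not isolated)
Conditions: SmI2, HMPA, t-BuOH, THF, −78 → 23 °C
Reagents that add atoms: none
Why: Samarium diiodide ketyl–olefin cyclisation, in which the C8 ketyl adds 6-exo-trig to the enoate β-carbon C9 through a chair with the C11 arm and the HMPA-ligated O–Sm group both equatorial (the bulky O–Sm group avoids the axial C20 methyl, so C17 is axial), setting C9 and C8 trans, after which the trivalent samarium alkoxide closes the trans-fused γ-lactone on warming.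

Step 7
Reactants: 11 tricyclic lactone silyl enol ether
Product: 12 Δ1-3-keto lactone (4-monomethyl; 3-oxo-Δ1, otherwise as 11)
Conditions: Pd(OAc)2 (1.1 equiv), DMSO/MeCN, 50 °C
Reagents that add atoms: none
Why: Saegusa–Ito oxidation converts the silyl enol ether into a palladium enolate that loses β-hydride from C1, which fixes the enone as Δ1 and leaves C4–H as the only enolisable position of the ketone.

Step 8
Reactants: 12 Δ1-3-keto lactone
Product: 14 3-oxo-13,14,15,16-tetranorlabd-1-en-12,8-olide (4,4-dimethyl enone lactone), via lithium dienolate 13 (not isolated)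
Conditions: LiN(SiMe3)2 (1.0 equiv), THF, −78 → −30 °C; then MeI, −30 → 0 °C
Reagents that add atoms: iodomethane, CI
Why: α′-Alkylation of a cross-conjugated dienolate: with no γ-hydrogen (C10 is quaternary) C4–H is the only acidic site of the enone, the ketone is several pKa units more acidic than the lactone so one equivalent of base under equilibrating conditions enolises it alone, and C-methylation turns C4 into the achiral gem-dimethyl carbon.

Step 9
Reactants: 14 4,4-dimethyl enone lactone
Product: 16 3-(trifluoromethanesulfonyloxy)-13,14,15,16-tetranorlabd-2-en-12,8-olide (Δ2-enol triflate), via lithium enolate 15 (not isolated)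
Conditions: LiBH(s-Bu)3, THF, −78 °C; then PhNTf2, −78 → 0 °C
Reagents that add atoms: N-phenylbis(trifluoromethanesulfonimide), O=S(=O)(N(c1ccccc1)S(=O)(=O)C(F)(F)F)C(F)(F)F
Why: Conjugate hydride reduction of the enone (1,2-attack is blocked by the C4 gem-dimethyl group) gives the Δ2 lithium enolate regiospecifically, which the triflimide traps on oxygen (reductive enol triflate formation).

Step 10
Reactants: 16 Δ2-enol triflate
Product: 17 3-bromo-13,14,15,16-tetranorlabd-2-en-12,8-olide (alkenyl bromide)
Conditions: Ni(cod)2 (10 mol%), LiBr, DMA/THF, 23 °C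
Reagents that add atoms: lithium bromide, [Li+].[Br-]
Why: Nickel-catalysed halogen exchange of an enol triflate: oxidative addition of zerovalent nickel into the C3–O bond, triflate/bromide exchange and C–Br reductive elimination give the alkenyl bromide without moving the double bond.

Step 11
Reactants: 17 alkenyl bromide
Product: 18 (3R,5S,8S,9S,10R)-3-bromo-13,14,15,16-tetranorlabdan-12,8-olide (bromo lactone, bromine equatorial)
Conditions: Mn(dpm)3 (cat., dpm = dipivaloylmethanato), PhSiH3, t-BuOOH, i-PrOH, 23 °C
Reagents that add atoms: none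
Why: Metal hydride hydrogen-atom-transfer hydrogenation, which tolerates alkenyl halides: H• adds to C2, and the α-bromo radical at C3 takes the second hydrogen on its axial face, away from the axial C4 methyl, so the bromine ends equatorial (thermodynamic stereocontrol) with the C3 configuration of the target.

Step 12
Reactants: 18 bromo lactone
Product: 19 3-bromo-13,14,15,16-tetranorlabdane-8,12-diol
Conditions: LiBH4, THF, 0 → 40 °C
Reagents that add atoms: none
Why: Borohydride reduction of the lactone to the 8,12-diol, LiBH4 being chosen because it leaves the hindered secondary bromide alone.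

Step 13
Reactants: 19 8,12-diol
Product: 20 8,12-bis(triethylsilyl) ether of 19
Conditions: Et3SiOTf, 2,6-lutidine, CH2Cl2, −40 → 0 °C
Reagents that add atoms: triethylsilyl triflate, CC[Si](CC)(CC)OS(=O)(=O)C(F)(F)F
Why: Silyl triflate silylation covers both hydroxyls, including the hindered tertiary C8–OH, which would otherwise close the 8,12-ether ring as soon as C12 carries a leaving group.

Step 14
Reactants: 20 bis(triethylsilyl) ether
Product: 21 3-bromo-8-(triethylsilyloxy)-13,14,15,16-tetranorlabdan-12-ol
Conditions: PPTS (cat.), MeOH/CH2Cl2, 0 °C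
Reagents that add atoms: none
Why: Acid-catalysed methanolysis cleaves the unhindered primary silyl ether much faster than the tertiary one (selective desilylation).

Step 15
Reactants: 21 C12 alcohol
Product: 22 3-bromo-12-iodo-8-(triethylsilyloxy)-13,14,15,16-tetranorlabdane
Conditions: I2, PPh3, imidazole, CH2Cl2, 0 → 23 °C
Reagents that add atoms: iodine, II
Why: Appel-type iodination converts the primary alcohol into the iodide by SN2 displacement at C12, the imidazole-buffered medium sparing the tertiary silyl ether.

Step 16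
Reactants: 23 (S)-lactic acid
Product: 24 (2S,5S)-2-tert-butyl-5-methyl-1,3-dioxolan-4-one
Conditions: t-BuCHO, TsOH (cat.), pentane, reflux with water separation; crystallisation at low temperature
Reagents that add atoms: pivalaldehyde, CC(C)(C)C=O
Why: Acid-catalysed acetalisation with removal of water gives Seebach's dioxolanone; the lactate stereocentre is untouched and the new acetal centre equilibrates to the cis isomer, which is obtained pure by crystallisation.

Step 17
Reactants: 24 (2S,5S)-2-tert-butyl-5-methyl-1,3-dioxolan-4-one; 22 C12 iodide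
Product: 26 (2S,5R)-2-tert-butyl-5-methyl-5-(C12-alkyl)-1,3-dioxolan-4-one (the C11–C12 chain of 22 on the dioxolanone carbon that becomes C13, trans to tert-butyl), via lithium enolate 25 (not isolated)
Conditions: LiN(i-Pr)2, THF, −78 °C; then 22, HMPA, −78 → −30 °C
Reagents that add atoms: none
Why: Seebach alkylation with self-regeneration of the stereocentre: the planar lithium enolate is alkylated by the primary iodide (SN2) on the face opposite the tert-butyl group, so C12 takes the place of the former lactate hydrogen and C13 is formed with the configuration of the target.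

Step 18
Reactants: 26 alkylated dioxolanone
Product: 27 2-tert-butyl-4-hydroxy-1,3-dioxolane (lactol of 26, anomeric mixture)
Conditions: i-Bu2AlH, CH2Cl2, −78 °C
Reagents that add atoms: none
Why: Low-temperature i-Bu2AlH reduction stops at the tetrahedral aluminium hemiacetal and gives the lactol (partial reduction of a lactone).

Step 19
Reactants: 27 lactol
Product: 29 (3R,5S,8S,9S,10R,13R)-3-bromo-8-(triethylsilyloxy)labd-14-en-13-ol, via hydroxy aldehyde 28 (not isolated)
Conditions: Ph3PCH3Br, KOt-Bu (excess ylide), THF, 0 → 40 °C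
Reagents that add atoms: methyltriphenylphosphonium bromide, C[P+](c1ccccc1)(c1ccccc1)c1ccccc1.[Br-]
Why: Wittig methylenation of a lactol: base opens the hemiacetal, pivalaldehyde is lost from the resulting hemiacetal alkoxide, and the unmasked α-alkoxy aldehyde, which has no α-hydrogen, is methylenated to the vinyl carbinol without touching C13.

Step 20
Reactants: 29 8-O-triethylsilyl ether
Product: 30 (3R,5S,8S,9S,10R,13R)-3-bromolabd-14-ene-8,13-diol (target, CNP0150870.4)
Conditions: Bu4NF, THF, 23 → 45 °C
Reagents that add atoms: none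
Why: Fluoride-mediated desilylation removes the tertiary silyl ether under non-acidic conditions, which keeps the tertiary allylic alcohol from ionising.

**Compound list**
1 | ethyl vinyl ketone (pent-1-en-3-one) | CCC(=O)C=C | starting material
2 | (Z)-3-(triisopropylsilyloxy)penta-1,3-diene | C=C/C(O[Si](C(C)C)(C(C)C)C(C)C)=C/C | intermediate
3 | hex-5-en-2-one | CC(=O)CCC=C | starting material
4 | 4-(1,2,4-trioxolan-3-yl)butan-2-one (ozonide of 3) | CC(=O)CCC1OCOO1 | intermediate
5 | 4-oxopentanal | CC(=O)CCC=O | intermediate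
6 | 2-(triphenylphosphoranylidene)propanal | CC(C=O)=P(c1ccccc1)(c1ccccc1)c1ccccc1 | starting material
7 | (E)-2-methyl-6-oxohept-2-enal | O=C/C(C)=C/CCC(C)=O | intermediate
8 | (1R,5S,6R)-1,5-dimethyl-6-(3-oxobutyl)-4-(triisopropylsilyloxy)cyclohex-3-ene-1-carbaldehyde | O=C[C@]1(C)CC=C(O[Si](C(C)C)(C(C)C)C(C)C)[C@@H](C)[C@H]1CCC(C)=O | intermediate
9 | ethyl (E)-3-[1,5-dimethyl-6-(3-oxobutyl)-4-(triisopropylsilyloxy)cyclohex-3-en-1-yl]prop-2-enoate, ring configuration as in 8 | CCOC(=O)/C=C/[C@]1(C)CC=C(O[Si](C(C)C)(C(C)C)C(C)C)[C@@H](C)[C@H]1CCC(C)=O | intermediate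
10 | hydroxy ester (bicyclic C8 carbinol with C9–CH2CO2Et, formed as its samarium alkoxide) | CCOC(=O)C[C@H]1[C@]2(C)CC=C(O[Si](C(C)C)(C(C)C)C(C)C)[C@@H](C)[C@H]2CC[C@]1(C)O | intermediate
11 | tricyclic 12,8-lactone, 3-triisopropylsilyloxy-Δ2, one C4 methyl | O=C1C[C@H]2[C@]3(C)CC=C(O[Si](C(C)C)(C(C)C)C(C)C)[C@@H](C)[C@H]3CC[C@]2(C)O1 | intermediate
12 | Δ1-3-keto 12,8-lactone, one C4 methyl | O=C1C[C@H]2[C@]3(C)C=CC(=O)[C@@H](C)[C@H]3CC[C@]2(C)O1 | intermediate
13 | lithium cross-conjugated dienolate of 12 | O=C1C[C@H]2[C@]3(C)C=CC([O-])=C(C)[C@H]3CC[C@]2(C)O1.[Li+] | intermediate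
14 | 3-oxo-13,14,15,16-tetranorlabd-1-en-12,8-olide | O=C1C[C@H]2[C@]3(C)C=CC(=O)C(C)(C)[C@H]3CC[C@]2(C)O1 | intermediate
15 | lithium Δ2-enolate from 14 | O=C1C[C@H]2[C@]3(C)CC=C([O-])C(C)(C)[C@H]3CC[C@]2(C)O1.[Li+] | intermediate
16 | 3-(trifluoromethanesulfonyloxy)-13,14,15,16-tetranorlabd-2-en-12,8-olide | O=C1C[C@H]2[C@]3(C)CC=C(OS(=O)(=O)C(F)(F)F)C(C)(C)[C@H]3CC[C@]2(C)O1 | intermediate
17 | 3-bromo-13,14,15,16-tetranorlabd-2-en-12,8-olide | O=C1C[C@H]2[C@]3(C)CC=C(Br)C(C)(C)[C@H]3CC[C@]2(C)O1 | intermediate
18 | (3R,5S,8S,9S,10R)-3-bromo-13,14,15,16-tetranorlabdan-12,8-olide | O=C1C[C@H]2[C@]3(C)CC[C@@H](Br)C(C)(C)[C@H]3CC[C@]2(C)O1 | intermediate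
19 | 3-bromo-13,14,15,16-tetranorlabdane-8,12-diol | OCC[C@H]1[C@]2(C)CC[C@@H](Br)C(C)(C)[C@H]2CC[C@]1(C)O | intermediate
20 | 3-bromo-8,12-bis(triethylsilyloxy)-13,14,15,16-tetranorlabdane | CC[Si](CC)(CC)OCC[C@H]1[C@]2(C)CC[C@@H](Br)C(C)(C)[C@H]2CC[C@]1(C)O[Si](CC)(CC)CC | intermediate
21 | 3-bromo-8-(triethylsilyloxy)-13,14,15,16-tetranorlabdan-12-ol | OCC[C@H]1[C@]2(C)CC[C@@H](Br)C(C)(C)[C@H]2CC[C@]1(C)O[Si](CC)(CC)CC | intermediate
22 | 3-bromo-12-iodo-8-(triethylsilyloxy)-13,14,15,16-tetranorlabdane | ICC[C@H]1[C@]2(C)CC[C@@H](Br)C(C)(C)[C@H]2CC[C@]1(C)O[Si](CC)(CC)CC | intermediate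
23 | (S)-lactic acid | C[C@H](O)C(=O)O | starting material
24 | (2S,5S)-2-tert-butyl-5-methyl-1,3-dioxolan-4-one | C[C@@H]1O[C@H](C(C)(C)C)OC1=O | intermediate
25 | lithium enolate of 24 | CC1=C([O-])O[C@@H](C(C)(C)C)O1.[Li+] | intermediate
26 | (2S,5R)-2-tert-butyl-5-methyl-5-(C12-alkyl)-1,3-dioxolan-4-one | O=C1O[C@@H](C(C)(C)C)O[C@]1(C)CC[C@H]2[C@]3(C)CC[C@@H](Br)C(C)(C)[C@H]3CC[C@]2(C)O[Si](CC)(CC)CC | intermediate
27 | lactol of 26 (2-tert-butyl-4-hydroxy-1,3-dioxolane, anomeric mixture) | OC1O[C@@H](C(C)(C)C)O[C@]1(C)CC[C@H]2[C@]3(C)CC[C@@H](Br)C(C)(C)[C@H]3CC[C@]2(C)O[Si](CC)(CC)CC | intermediate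
28 | (13R)-3-bromo-13-hydroxy-8-(triethylsilyloxy)-15-norlabdan-14-al | O=C[C@](C)(O)CC[C@H]1[C@]2(C)CC[C@@H](Br)C(C)(C)[C@H]2CC[C@]1(C)O[Si](CC)(CC)CC | intermediate
29 | (3R,5S,8S,9S,10R,13R)-3-bromo-8-(triethylsilyloxy)labd-14-en-13-ol | C=C[C@](C)(O)CC[C@H]1[C@]2(C)CC[C@@H](Br)C(C)(C)[C@H]2CC[C@]1(C)O[Si](CC)(CC)CC | intermediate
30 | (3R,5S,8S,9S,10R,13R)-3-bromolabd-14-ene-8,13-diol | C=C[C@](C)(O)CC[C@H]1[C@]2(C)CC[C@@H](Br)C(C)(C)[C@H]2CC[C@]1(C)O | target

**Step count**
Total: 20 steps. Longest linear sequence: 18 steps (steps 2–15, then 17–20, from hex-5-en-2-one); steps 1 and 16 are side branches.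

**Steps most likely to fail**

Step 4. The β-alkyl α-methyl enal may turn over too slowly at the temperatures where the catalyst keeps its selectivity, so that desilylation of the diene or Mukaiyama-type addition overtakes the cycloaddition, or the enantioselectivity erodes. Fallback: setting out from 2 and 7, the same cycloaddition is run with an achiral Lewis acid (Me2AlCl, CH2Cl2, −78 → −20 °C), which should give 8 together with its enantiomer ent-8 F1. Wittig olefination as in step 5 then gives 9 together with ent-9 F2, and the two are separated by preparative chromatography on a chiral stationary phase, using the enoate chromophore for detection. The route is rejoined at 9.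

Step 6. Simple reduction of the enoate or the ketone may compete with ring closure, or the ketyl may close with the O–Sm group axial and give the C8 epimer. Fallback: setting out from 9, kinetic enolisation of the methyl ketone (LiN(i-Pr)2, t-BuMe2SiCl, HMPA, THF, −78 °C) gives the terminal silyl enol ether F3. Iron-catalysed hydrogen-atom-transfer reductive cyclisation (Fe(acac)3, PhSiH3, EtOH/ethylene glycol, 60 °C) generates the C8 α-silyloxy radical by H• addition to the 1,1-disubstituted enol ether, which reacts ahead of the trisubstituted ring A enol ether, and closes ring B onto the enoate to give the C8 silyl ether ester F4. Saegusa–Ito oxidation of its ring A enol ether (Pd(OAc)2, DMSO/MeCN) gives the enone ester F5, and HF·pyridine followed by catalytic TsOH removes the tertiary silyl group and closes the lactone. The route is rejoined at 12.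

Step 17. The dioxolanone enolate may decompose before the unactivated primary iodide is consumed, giving low conversion. Fallback: setting out from 21, Dess–Martin oxidation gives the C12 aldehyde F6, and Wittig olefination with Ph3P=C(CH3)CO2Et gives the (E)-2-methyl enoate F7. i-Bu2AlH reduction gives the allylic alcohol F8. Sharpless asymmetric epoxidation (Ti(O-i-Pr)4, L-(+)-diethyl tartrate, t-BuOOH, CH2Cl2, −20 °C) gives the (2S,3S)-epoxy alcohol F9 and sets C13. Hydride opening at the less substituted C12 (i-Bu2AlH, CH2Cl2) gives the 13,14-diol F10, and Parikh–Doering oxidation of its primary hydroxyl (SO3·pyridine, DMSO, Et3N) gives the hydroxy aldehyde. The route is rejoined at 28, which is methylenated as in step 19 to 29.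

**Further compounds**
F1 | step 4 | ent-8, (1S,5R,6S)-1,5-dimethyl-6-(3-oxobutyl)-4-(triisopropylsilyloxy)cyclohex-3-ene-1-carbaldehyde | O=C[C@@]1(C)CC=C(O[Si](C(C)C)(C(C)C)C(C)C)[C@H](C)[C@@H]1CCC(C)=O
F2 | step 4 | ent-9, enantiomer of keto enoate 9 | CCOC(=O)/C=C/[C@@]1(C)CC=C(O[Si](C(C)C)(C(C)C)C(C)C)[C@H](C)[C@@H]1CCC(C)=O
F3 | step 6 | terminal tert-butyldimethylsilyl enol ether of the methyl ketone of 9 | CCOC(=O)/C=C/[C@]1(C)CC=C(O[Si](C(C)C)(C(C)C)C(C)C)[C@@H](C)[C@H]1CCC(=C)O[Si](C)(C)C(C)(C)C
F4 | step 6 | ring B-closed ester with C8 tert-butyldimethylsilyl ether and ring A silyl enol ether | CCOC(=O)C[C@H]1[C@]2(C)CC=C(O[Si](C(C)C)(C(C)C)C(C)C)[C@@H](C)[C@H]2CC[C@]1(C)O[Si](C)(C)C(C)(C)C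
F5 | step 6 | Δ1-3-keto ester with C8 tert-butyldimethylsilyl ether | CCOC(=O)C[C@H]1[C@]2(C)C=CC(=O)[C@@H](C)[C@H]2CC[C@]1(C)O[Si](C)(C)C(C)(C)C
F6 | step 17 | 3-bromo-8-(triethylsilyloxy)-13,14,15,16-tetranorlabdan-12-al | O=CC[C@H]1[C@]2(C)CC[C@@H](Br)C(C)(C)[C@H]2CC[C@]1(C)O[Si](CC)(CC)CC
F7 | step 17 | ethyl (E)-2-methylbut-2-enoate homologue of F6 (C12=C13 enoate, C14 ester) | CCOC(=O)/C(C)=C/C[C@H]1[C@]2(C)CC[C@@H](Br)C(C)(C)[C@H]2CC[C@]1(C)O[Si](CC)(CC)CC
F8 | step 17 | (E)-allylic alcohol (C12=C13, C14 hydroxyl) | OC/C(C)=C/C[C@H]1[C@]2(C)CC[C@@H](Br)C(C)(C)[C@H]2CC[C@]1(C)O[Si](CC)(CC)CC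
F9 | step 17 | (2S,3S)-epoxy alcohol (12,13-epoxide, C14 hydroxyl) | OC[C@]1(C)O[C@H]1C[C@H]2[C@]3(C)CC[C@@H](Br)C(C)(C)[C@H]3CC[C@]2(C)O[Si](CC)(CC)CC
F10 | step 17 | (13R)-3-bromo-8-(triethylsilyloxy)-15-norlabdane-13,14-diol | OC[C@](C)(O)CC[C@H]1[C@]2(C)CC[C@@H](Br)C(C)(C)[C@H]2CC[C@]1(C)O[Si](CC)(CC)CC
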